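**Retrosynthetic overview**

1. Target 19 (chain numbered C1 at the guaiacyl ring to C7 at the catechol ring; (3R,5S), which is the 1,3-syn diacetate) comes from hydrogenolysis of three benzyl ethers, diacetylation, and a chelation-controlled syn reduction of a C3 ketone directed by the C5 hydroxyl.
2. The C3 ketone comes from oxidative cleavage of a C3 methylidene group; the C5 hydroxyl comes from stereoretentive oxidation of a C5–B bond.
3. Feature used: in the open C1–C7 chain, C4–C5 is a two-carbon link between C3 and the C6–C7–catechol arm, and C5 carries oxygen. C4–C5 is therefore taken as a vinyl group on boron: C5–C6 forms by 1,2-migration of the arylethyl group from boron, and C3–C4 by coupling with an alkenyl triflate, three components in one operation.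
4. Components: an arylethyl pinacol boronate (from 3,4-bis(benzyloxy)benzaldehyde by methylenation and hydroboration), halide-free vinyllithium (from tetravinyltin), and the kinetic enol triflate of O-benzylzingerone.
5. No ring is formed anywhere in the route; both benzene rings are bought in.

Key step: step 6

Assumption: the (Sp,Sp) enantiomer of the MandyPhos ligand is taken to send the migrating group to the Re face of the boron-bearing vinyl carbon, giving (S)-12; if the sense of induction is the opposite, the (Rp,Rp) ligand is used and nothing else changes.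

**Route**

Step 1
Reactants: 1 3,4-bis(benzyloxy)benzaldehyde
Product: 2 1,2-bis(benzyloxy)-4-ethenylbenzene
Conditions: Ph3PCH3Br, KOtBu, THF, 0 °C to rt
Reagents that add atoms: methyltriphenylphosphonium bromide, C[P+](c1ccccc1)(c1ccccc1)c1ccccc1.[Br-]
Why: Wittig methylenation of an aromatic aldehyde with the non-stabilised ylide is dependable, and the benzyl ethers are inert to it.

Step 2
Reactants: 2 1,2-bis(benzyloxy)-4-ethenylbenzene; 3 pinacolborane
Product: 4 2-{2-[3,4-bis(benzyloxy)phenyl]ethyl}-4,4,5,5-tetramethyl-1,3,2-dioxaborolane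
Conditions: [Ir(cod)Cl]2 (1.5 mol%), dppe (3 mol%), CH2Cl2, rt
Reagents that add atoms: none
Why: Iridium-catalysed hydroboration of a vinylarene with pinacolborane places boron on the terminal carbon (anti-Markovnikov), so the linear primary alkylboronate should form.

Step 3
Reactants: 5 zingerone
Product: 6 4-[4-(benzyloxy)-3-methoxyphenyl]butan-2-one
Conditions: BnBr, K2CO3, DMF, rt
Reagents that add atoms: benzyl bromide, BrCc1ccccc1
Why: Williamson etherification, in which carbonate deprotonates only the phenol, so O-benzylation occurs without touching the ketone α-positions.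

Step 4
Reactants: 6 4-[4-(benzyloxy)-3-methoxyphenyl]butan-2-one
Product: 8 4-[4-(benzyloxy)-3-methoxyphenyl]but-1-en-2-yl trifluoromethanesulfonate, via lithium enolate 7 (not isolated)
Conditions: LDA, THF, −78 °C; PhNTf2, −78 °C to 0 °C
Reagents that add atoms: N-phenylbis(trifluoromethanesulfonimide), O=S(=O)(N(c1ccccc1)S(=O)(=O)C(F)(F)F)C(F)(F)F
Why: Kinetic deprotonation of the methyl ketone by LDA at −78 °C removes a proton from the less hindered methyl group, and O-sulfonylation of that terminal enolate (enol triflate formation) should give the 1,1-disubstituted alkenyl triflate.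

Step 5
Reactants: 9 tetraethenylstannane (tetravinyltin)
Product: 10 ethenyllithium (vinyllithium), halide-free
Conditions: n-BuLi (4 equiv), pentane, rt; precipitate filtered under argon, washed with pentane, dissolved in THF and titrated
Reagents that add atoms: n-butyllithium, [Li]CCCC
Why: Tin–lithium exchange is driven by precipitation of vinyllithium from pentane and gives a reagent free of halide and of residual vinylstannanes, both of which would interfere with the palladium step.

Step 6
Reactants: 4 2-{2-[3,4-bis(benzyloxy)phenyl]ethyl}-4,4,5,5-tetramethyl-1,3,2-dioxaborolane; 10 vinyllithium; 8 4-[4-(benzyloxy)-3-methoxyphenyl]but-1-en-2-yl trifluoromethanesulfonate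
Product: 12 2-[(3S)-1-[3,4-bis(benzyloxy)phenyl]-7-[4-(benzyloxy)-3-methoxyphenyl]-5-methylideneheptan-3-yl]-4,4,5,5-tetramethyl-1,3,2-dioxaborolane, via vinylboron ate complex 11 (not isolated)
Conditions: 4, 10 (1.0 equiv), THF, 0 °C to rt; then 8 (1.1 equiv), Pd(OAc)2 (2 mol%), (Sp,Sp)-MandyPhos (a 1,1′-bis(diarylphosphino)-2,2′-bis[α-(dimethylamino)benzyl]ferrocene, aryl = 3,5-dimethylphenyl as first choice; 2.4 mol%), THF, 60 °C
Reagents that add atoms: none
Why: Zerovalent palladium formed from Pd(OAc)2 and the bisphosphine inserts into the C–O bond of triflate 8, and the resulting cationic divalent alkenylpalladium binds the vinyl group of ate complex 11 and acts as a π-acid, which induces 1,2-migration of the arylethyl group from boron to the boron-bearing carbon anti to palladium (C5–C6), after which reductive elimination joins C4 to C3 and returns zerovalent palladium. The closest known reaction type is this same transformation, the palladium-catalysed enantioselective conjunctive cross-coupling of alkyl(vinyl)boron ate complexes with alkenyl triflates, applied here to a primary alkyl migrating group and an unhindered 1,1-disubstituted alkenyl triflate. The step closes no ring. The one new stereocentre (C5, S) is controlled by the chiral ferrocenyl bisphosphine, which decides which face of the coordinated vinyl group palladium occupies, so that the arylethyl group arrives on the Re face of the boron-bearing carbon. The step needs the metalate shift to outrun direct transmetalation of vinyl or arylethyl to palladium and β-hydride elimination; the wide-bite-angle ligand, the non-coordinating triflate and the halide-free vinyllithium keep palladium cationic and open to alkene binding, and the alkyl(alkenyl)palladium intermediate is expected to eliminate reductively faster than it loses hydride.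

Step 7
Reactants: 12 the (S)-boronate
Product: 13 (3S)-1-[3,4-bis(benzyloxy)phenyl]-7-[4-(benzyloxy)-3-methoxyphenyl]-5-methylideneheptan-3-ol
Conditions: H2O2 (30% aq), NaOH (3 M aq), THF, 0 °C to rt
Reagents that add atoms: hydrogen peroxide, OO
Why: Oxidation of the C–B bond by alkaline peroxide proceeds by 1,2-shift of carbon from boron to oxygen with retention, so the (S)-boronate should give the (S)-alcohol, and the unactivated 1,1-disubstituted alkene is not attacked by basic peroxide.

Step 8
Reactants: 13 the (S)-homoallylic alcohol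
Product: 15 (5S)-7-[3,4-bis(benzyloxy)phenyl]-1-[4-(benzyloxy)-3-methoxyphenyl]-5-hydroxyheptan-3-one, via triol 14 (not isolated)
Conditions: K2OsO4·2H2O (2 mol%), NaIO4 (4 equiv), 2,6-lutidine (2 equiv), 1,4-dioxane/H2O 3:1, rt
Reagents that add atoms: sodium periodate, [Na+].[O-]I(=O)(=O)=O (terminal oxidant; the oxygen is delivered through catalytic osmium tetroxide, O=[Os](=O)(=O)=O, formed in the flask)
Why: Lemieux–Johnson cleavage (osmium-catalysed dihydroxylation of the methylidene group, then periodate glycol cleavage, buffered by 2,6-lutidine) should give the C3 ketone, because the C5 hydroxyl is 1,3-related and not cleavable and the benzyl ethers and electron-rich rings are far less exposed than they would be to ozone.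

Step 9
Reactants: 15 the (5S)-β-hydroxy ketone
Product: 17 (3R,5S)-7-[3,4-bis(benzyloxy)phenyl]-1-[4-(benzyloxy)-3-methoxyphenyl]heptane-3,5-diol, via diethylboron chelate 16 (not isolated)
Conditions: Et2BOMe, THF/MeOH 4:1, −78 °C; NaBH4, −78 °C; AcOH, then co-evaporation with MeOH
Reagents that add atoms: none
Why: Narasaka–Prasad reduction, in which boron ties the C5 oxygen and the C3 carbonyl into a six-membered half-chair chelate with both chains pseudo-equatorial and external hydride attacks axially, so the (5S) centre should set (3R) and give the 1,3-syn diol.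

Step 10
Reactants: 17 the (3R,5S)-diol
Product: 18 (3R,5S)-7-[3,4-bis(benzyloxy)phenyl]-1-[4-(benzyloxy)-3-methoxyphenyl]heptane-3,5-diyl diacetate
Conditions: Ac2O, pyridine, DMAP (cat.), CH2Cl2, rt
Reagents that add atoms: acetic anhydride, CC(=O)OC(C)=O
Why: DMAP-catalysed acylation esterifies both secondary alcohols without touching the stereocentres, and because all three phenols are still benzylated the acetates can only go onto C3 and C5.

Step 11
Reactants: 18 the tribenzyl diacetate
Product: 19 (3R,5S)-7-(3,4-dihydroxyphenyl)-1-(4-hydroxy-3-methoxyphenyl)heptane-3,5-diyl diacetate (target)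
Conditions: H2 (1 atm), Pd/C (10%), EtOAc, rt
Reagents that add atoms: none
Why: Palladium-catalysed hydrogenolysis cleaves the three benzyl aryl ethers under neutral conditions, while the C3 and C5 acetates are neither benzylic nor allylic and should stay in place with their configuration.

**Compound list**

1 | 3,4-bis(benzyloxy)benzaldehyde | O=Cc1ccc(OCc2ccccc2)c(OCc2ccccc2)c1 | starting material
2 | 1,2-bis(benzyloxy)-4-ethenylbenzene | C=Cc1ccc(OCc2ccccc2)c(OCc2ccccc2)c1 | intermediate
3 | pinacolborane (4,4,5,5-tetramethyl-1,3,2-dioxaborolane) | CC1(C)OBOC1(C)C | starting material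
4 | 2-{2-[3,4-bis(benzyloxy)phenyl]ethyl}-4,4,5,5-tetramethyl-1,3,2-dioxaborolane | CC1(C)OB(CCc2ccc(OCc3ccccc3)c(OCc3ccccc3)c2)OC1(C)C | intermediate
5 | zingerone, 4-(4-hydroxy-3-methoxyphenyl)butan-2-one | CC(=O)CCc1ccc(O)c(OC)c1 | starting material
6 | 4-[4-(benzyloxy)-3-methoxyphenyl]butan-2-one | CC(=O)CCc1ccc(OCc2ccccc2)c(OC)c1 | intermediate
7 | lithium 4-[4-(benzyloxy)-3-methoxyphenyl]but-1-en-2-olate | [Li]OC(=C)CCc1ccc(OCc2ccccc2)c(OC)c1 | intermediate
8 | 4-[4-(benzyloxy)-3-methoxyphenyl]but-1-en-2-yl trifluoromethanesulfonate | C=C(CCc1ccc(OCc2ccccc2)c(OC)c1)OS(=O)(=O)C(F)(F)F | intermediate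
9 | tetraethenylstannane (tetravinyltin) | C=C[Sn](C=C)(C=C)C=C | starting material
10 | ethenyllithium (vinyllithium) | [Li]C=C | intermediate
11 | lithium {2-[3,4-bis(benzyloxy)phenyl]ethyl}(ethenyl)(pinacolato)borate | [Li+].C=C[B-]1(CCc2ccc(OCc3ccccc3)c(OCc3ccccc3)c2)OC(C)(C)C(C)(C)O1 | intermediate
12 | 2-[(3S)-1-[3,4-bis(benzyloxy)phenyl]-7-[4-(benzyloxy)-3-methoxyphenyl]-5-methylideneheptan-3-yl]-4,4,5,5-tetramethyl-1,3,2-dioxaborolane | C=C(CCc1ccc(OCc2ccccc2)c(OC)c1)C[C@H](CCc1ccc(OCc2ccccc2)c(OCc2ccccc2)c1)B1OC(C)(C)C(C)(C)O1 | intermediate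
13 | (3S)-1-[3,4-bis(benzyloxy)phenyl]-7-[4-(benzyloxy)-3-methoxyphenyl]-5-methylideneheptan-3-ol | C=C(CCc1ccc(OCc2ccccc2)c(OC)c1)C[C@H](CCc1ccc(OCc2ccccc2)c(OCc2ccccc2)c1)O | intermediate
14 | (4S)-6-[3,4-bis(benzyloxy)phenyl]-2-{2-[4-(benzyloxy)-3-methoxyphenyl]ethyl}hexane-1,2,4-triol, both C2 epimers | OCC(O)(CCc1ccc(OCc2ccccc2)c(OC)c1)C[C@H](CCc1ccc(OCc2ccccc2)c(OCc2ccccc2)c1)O | intermediate
15 | (5S)-7-[3,4-bis(benzyloxy)phenyl]-1-[4-(benzyloxy)-3-methoxyphenyl]-5-hydroxyheptan-3-one | O=C(CCc1ccc(OCc2ccccc2)c(OC)c1)C[C@H](CCc1ccc(OCc2ccccc2)c(OCc2ccccc2)c1)O | intermediate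
16 | (5S)-7-[3,4-bis(benzyloxy)phenyl]-1-[4-(benzyloxy)-3-methoxyphenyl]-5-[(diethylboranyl)oxy]heptan-3-one (ketone oxygen coordinated to boron in a six-membered chelate; dative bond not drawn) | O=C(CCc1ccc(OCc2ccccc2)c(OC)c1)C[C@H](CCc1ccc(OCc2ccccc2)c(OCc2ccccc2)c1)OB(CC)CC | intermediate
17 | (3R,5S)-7-[3,4-bis(benzyloxy)phenyl]-1-[4-(benzyloxy)-3-methoxyphenyl]heptane-3,5-diol (1,3-syn) | COc1cc(CC[C@H](C[C@H](CCc2ccc(OCc3ccccc3)c(OCc3ccccc3)c2)O)O)ccc1OCc1ccccc1 | intermediate
18 | (3R,5S)-7-[3,4-bis(benzyloxy)phenyl]-1-[4-(benzyloxy)-3-methoxyphenyl]heptane-3,5-diyl diacetate | COc1cc(CC[C@H](C[C@H](CCc2ccc(OCc3ccccc3)c(OCc3ccccc3)c2)OC(C)=O)OC(C)=O)ccc1OCc1ccccc1 | intermediate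
19 | (3R,5S)-7-(3,4-dihydroxyphenyl)-1-(4-hydroxy-3-methoxyphenyl)heptane-3,5-diyl diacetate | COc1cc(CC[C@H](C[C@H](CCc2ccc(O)c(O)c2)OC(C)=O)OC(C)=O)ccc1O | target

**Step count**

Total step count: 11.
Longest linear sequence: 8 steps (steps 1, 2, 6, 7, 8, 9, 10, 11 from 1; equally steps 3, 4, 6, 7, 8, 9, 10, 11 from 5).

**Steps most likely to fail, with fallbacks**

Step 6 (key step). Direct transmetalation of the vinyl or arylethyl group from the ate complex to palladium (Suzuki-type coupling) may outrun the metalate shift, or discrimination between the two faces of the bound vinyl group may be insufficient. The fallback builds the same C4–C5 bond by a reagent-controlled boron aldol reaction; it sets out from 1 and 6 and rejoins the route at 15.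
- Aldehyde 1 is homologated with (triphenylphosphoranylidene)acetaldehyde (toluene, 80 °C) to (E)-3-[3,4-bis(benzyloxy)phenyl]prop-2-enal F1.
- The C=C bond of F1 is reduced by organocatalytic transfer hydrogenation (Hantzsch ester, dibenzylammonium trifluoroacetate, THF) to 3-[3,4-bis(benzyloxy)phenyl]propanal F2.
- Ketone 6 is enolised on its methyl side with (−)-Ipc2BCl and Et3N (Et2O, −78 to 0 °C) to the diisopinocampheylboron enolate of 6 F3.
- F3 adds to F2 at −78 °C (Paterson aldol) to give the diisopinocampheylboron aldolate of 15 F4, and oxidative work-up (H2O2, pH 7 buffer, MeOH) releases 15; the route continues at step 9.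
- The reagent enantiomer must expose the Re face of the aldehyde; for methyl ketone enolates this is expected of (−)-Ipc2BCl, made from (+)-α-pinene.
- Aldols of this kind usually give lower enantiomeric purity than the catalytic route aims for, so an upgrade by crystallisation at diol 17 is foreseen.

Step 4. The kinetic terminal enolate may equilibrate to the internal enolate by proton transfer during the slow O-sulfonylation, which would give regioisomeric enol triflates. The fallback fixes the regiochemistry in a separate, isolable enol derivative; it sets out from 6 and rejoins the route at 8.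
- Ketone 6 is added to LDA in the presence of Me3SiCl (internal quench, THF, −78 °C) to give {4-[4-(benzyloxy)-3-methoxyphenyl]but-1-en-2-yl}oxy(trimethyl)silane F5.
- After purification, MeLi (THF, 0 °C) regenerates amine-free lithium enolate 7, which cannot equilibrate by proton transfer and is trapped with PhNTf2 to give 8.

Step 8. Over-oxidation next to the new ketone or base-promoted loss of water from the β-hydroxy ketone may occur under the osmium–periodate conditions. The fallback is ozonolysis, a cycloaddition–cycloreversion at low temperature with no base and no diol stage; it sets out from 13 and rejoins the route at 15.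
- Alcohol 13 is treated with ozone, dosed only to the point of alkene consumption (CH2Cl2/MeOH, −78 °C).
- Methanol traps the carbonyl oxide as (5S)-7-[3,4-bis(benzyloxy)phenyl]-1-[4-(benzyloxy)-3-methoxyphenyl]-3-hydroperoxy-3-methoxyheptan-5-ol F6 (both C3 epimers), which Me2S reduces to 15.
- The 1,1-disubstituted alkene reacts with ozone far faster than the alkoxyarenes or the benzyl ethers, and this difference in rate is what the dosing relies on.

**Further compounds**

F1 | step 6 | (E)-3-[3,4-bis(benzyloxy)phenyl]prop-2-enal | O=C/C=C/c1ccc(OCc2ccccc2)c(OCc2ccccc2)c1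
F2 | step 6 | 3-[3,4-bis(benzyloxy)phenyl]propanal | O=CCCc1ccc(OCc2ccccc2)c(OCc2ccccc2)c1
F3 | step 6 | diisopinocampheylboron enolate of 6 (isopinocampheyl groups from (+)-α-pinene) | C=C(CCc1ccc(OCc2ccccc2)c(OC)c1)OB([C@@H]1C[C@@H]2C[C@H]([C@H]1C)C2(C)C)[C@@H]1C[C@@H]2C[C@H]([C@H]1C)C2(C)C
F4 | step 6 | diisopinocampheylboron aldolate of 15 | O=C(CCc1ccc(OCc2ccccc2)c(OC)c1)C[C@H](CCc1ccc(OCc2ccccc2)c(OCc2ccccc2)c1)OB([C@@H]1C[C@@H]2C[C@H]([C@H]1C)C2(C)C)[C@@H]1C[C@@H]2C[C@H]([C@H]1C)C2(C)C
F5 | step 4 | {4-[4-(benzyloxy)-3-methoxyphenyl]but-1-en-2-yl}oxy(trimethyl)silane | C=C(CCc1ccc(OCc2ccccc2)c(OC)c1)O[Si](C)(C)C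
F6 | step 8 | (5S)-7-[3,4-bis(benzyloxy)phenyl]-1-[4-(benzyloxy)-3-methoxyphenyl]-3-hydroperoxy-3-methoxyheptan-5-ol, both C3 epimers | COC(OO)(CCc1ccc(OCc2ccccc2)c(OC)c1)C[C@H](CCc1ccc(OCc2ccccc2)c(OCc2ccccc2)c1)O
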